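Readings and results come from a simulation with constants of no real substance, and the scatter is random.

Compare two amounts in the red flask: the target and the unseen rest of the charge.

| flask | solid substrate | protic impurity | temperature | remark | time |
|---|---|---|---|---|---|
| red | 0.058 M | 2.9 mM | 90 °C | the very flask that is asked about, followed so far |  |
| teal | 0.087 M | 2.9 mM | 85 °C | run made earlier |  |
| flask | 0.058 M | 2.90 mM | 90 °C |  | 30 min |

- red (time / min: target / %, solid substrate / %): 2.50: 34.2, 0; 4.00: 34.6, 0; 6.00: 34.1, 0.1; 8.00: 33.3, 0; 12.0: 33.6, 0.3; 20.0: 33.6, 0.2; 30.0: 33.4, 0.2
- teal (time / min: target / %, solid substrate / %): 0.167: 6.4, 76.5; 0.500: 23.0, 30.9; 0.833: 35.8, 0; 1.33: 36.3, 0; 2.00: 36.2, 0.3; 2.50: 35.5, 0.2; 3.00: 35.8, 0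

(scatter of a reading: 0.3 percentage points)

- cedar: at 30 min raise the temperature by 25 K, then wait 1.0 h
- alder: at 30 min take out 90% of the target then present, then wait 1.0 h
- larch: change nothing and wait 1.0 h more

- solid, in amounts per volume of the solution: solid substrate
- target taken out counts as made
- at the start none of the solid substrate is in solution

- target, in percent of the solid substrate first charged, at 30 min
- the option that brings most further target ("none" if no option brings more than 2 percentage points) (cedar / alder / larch / none)
- target present, with what was taken out counted in, in percent of the solid substrate first charged, after cedar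
- target present, with what was taken out counted in, in percent of the solid substrate first charged, after larch

The red run holds target near 33.4% from 2.50 min to 30.0 min, and solid substrate reads 0.2% at the last of these times. The unseen rest, with both readings taken off, is therefore 66.4%. Target over unseen rest is the split ratio, 0.503. The teal run, cooler and with more solid substrate charged, reads higher, 0.558; the two settings differ together, so my own reckoning assumes that the gap comes from temperature and on that assumption expects cedar to lose target.

That reckoning takes the plateau as thermodynamic control, with the rest able to return. Larch then changes nothing. Alder takes out 90% of the target, what stays in the flask divides at the same ratio, and the gain is 20 percentage points, past the 2 points mark.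

The forecast gives 33.7% (33.3% to 34.1%), alder, 26% after cedar (22% to 34%) and 33.7% after larch (33.1% to 34.3%): “If it is equilibrium, removing target re-forms more from the pool, so alder is best.”

The flask gives 33.3% and picks alder, which brings 19 points; cedar ends at 27.9% and larch at 33.2%.

    starting material + protic impurity → quenched substrate (k = 2.48 L mol⁻¹ s⁻¹, Ea = 70.0 kJ mol⁻¹)
    starting material ⇌ target (K = 30.7, k = 0.241 s⁻¹, Ea = 94.0 kJ mol⁻¹, ΔH = −17.0 kJ mol⁻¹)
    isomer of the product ⇌ starting material (k = 0.0307 s⁻¹, Ea = 98.0 kJ mol⁻¹)
    target ⇌ isomer of the product (K = 1.83, k = 0.371 s⁻¹, Ea = 94.0 kJ mol⁻¹, ΔH = 12.0 kJ mol⁻¹)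
    solid substrate ⇌ starting material, rate k5*(cs5 - [starting material]) while solid is left; crystals form when [starting material] > cs5 (solubility = 32.0 mM, k = 0.0663 s⁻¹)
    (constants at 90 °C)

At 30 min the unseen rest of this flask is isomer of the product 60.9%, starting material 1.08% and quenched substrate 4.72%. Leaving the quenched part out puts the split ratio at 0.537. The neighbouring flask, with [protic impurity] raised to 0.012 M, holds quenched substrate 19.1%. Dividing the remainder at that ratio gives 28.3% target, and the neighbouring flask gives 28.3%.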